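**Plan**

1. Retrosynthesis: the O8 and O9 acyl groups come off first. The C14–O–C4 enol ether (bridged dihydropyran) is cut back to a C14 aldehyde and a 4α,15-epoxide, hence to a 4(15)-methylene guaianolide, and C13 is removed. C4–C5 and O–C6 are then cut together, which opens the cyclopentane and the γ-lactone to a cycloheptene acid with a but-3-ynyl chain on C1.
2. Enabling feature: the C4–C5 bond (β at C5, cyclopentane) and the lactone O–C6 bond (α at C6, γ-lactone) lie anti across C5–C6 of the seven-membered ring. This is the pattern left by anti addition of C4 and the C12 carboxylate to a C5=C6 cis-alkene.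
3. The cycloheptene is cut at C7–C11 (Claisen), C6=C7 (metathesis), C8–C9 (alkoxyallylboration), C10–C14 (enolate hydroxymethylation) and C1–C2 (conjugate addition), back to (S)-5-(hydroxymethyl)furan-2(5H)-one.
4. Forward ring order: butenolide, open chain, seven-membered ring (step 9), cyclopentane plus γ-lactone together (step 12), bridged dihydropyran (step 22).
5. Stereochemistry: C5 of the butenolide (chiral pool) controls C1 and is later relayed suprafacially to C7. C8/C9 come from the chiral allylborane, C5/C6 from tether and inversion in the gold step, C4 from convex-face epoxidation followed by inverting opening, and the side-chain centre from (R)-2-methylbutanoic acid.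

Key step: step 12

Remark: carbons carry guaiane numbers throughout (C12 lactone carbonyl, C14 and C15 the one-carbon branches on C10 and C4); α/β give the face a group occupies, or will occupy, in the guaianolide with H-1 and H-5 α.
Remark: the C10 configuration fixed in step 3 (C14 on the α face) is carried to step 21; it is assumed to equilibrate through the enol under the acid of step 22, where C10 becomes sp2.

**Route**

Step 1
Reactants: 1 (S)-5-(hydroxymethyl)furan-2(5H)-one
Product: 2 (S)-5-(chloromethyl)furan-2(5H)-one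
Conditions: PPh3, N-chlorosuccinimide, CH2Cl2, 0 °C → rt
Reagents that add atoms: N-chlorosuccinimide, O=C1CCC(=O)N1Cl
Why: Appel-type chlorination (chlorophosphonium activation, SN2 by chloride at the primary carbon) is neutral, so the base-sensitive butenolide and its C5 stereocentre are untouched.

Step 2
Reactants: 2 (S)-5-(chloromethyl)furan-2(5H)-one; 3 (4-bromobut-1-yn-1-yl)trimethylsilane
Product: 6 (4S,5S)-5-(chloromethyl)-4-[4-(trimethylsilyl)but-3-yn-1-yl]oxolan-2-one, via Grignard reagent 4 (not isolated), via silyl ketene acetal 5 (not isolated)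
Conditions: 3, Mg, THF, 40 °C; then 2, CuBr·SMe2 (10 mol%), Me3SiCl, THF, −78 °C, slow addition of 4; aqueous NH4Cl
Reagents that add atoms: none
Why: Copper-catalysed, silyl-chloride-accelerated conjugate addition of the Grignard reagent puts the side chain on C1 anti to the C5 chloromethyl group (4,5-trans lactone), and slow addition at −78 °C keeps free base low so that HCl is not lost from the butenolide.

Step 3
Reactants: 6 (4S,5S)-5-(chloromethyl)-4-[4-(trimethylsilyl)but-3-yn-1-yl]oxolan-2-one
Product: 7 (3R,4S,5S)-5-(chloromethyl)-3-(hydroxymethyl)-4-[4-(trimethylsilyl)but-3-yn-1-yl]oxolan-2-one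
Conditions: LiN(iPr)2, THF, −78 °C; CH2O (gas, from cracked paraformaldehyde), −78 → −40 °C; aqueous NH4Cl
Reagents that add atoms: formaldehyde, C=O
Why: Aldol addition of the lithium lactone enolate to monomeric formaldehyde takes place on the face opposite the adjacent C1 side chain, giving the 3,4-trans hydroxymethyl lactone (C14 installed, C10 set).

Step 4
Reactants: 7 (3R,4S,5S)-5-(chloromethyl)-3-(hydroxymethyl)-4-[4-(trimethylsilyl)but-3-yn-1-yl]oxolan-2-one
Product: 8 (3R,4S,5S)-5-(chloromethyl)-3-(hydroxymethyl)-4-[4-(trimethylsilyl)but-3-yn-1-yl]oxolan-2-ol (both anomers)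
Conditions: iBu2AlH (2.2 equiv), CH2Cl2, −78 °C; aqueous KNaC4H4O6
Reagents that add atoms: none
Why: Partial hydride reduction of the γ-lactone stops at the lactol because the aluminium hemiacetal survives at −78 °C until work-up, one further equivalent being consumed by the free hydroxyl.

Step 5
Reactants: 9 prop-2-en-1-ol
Product: 10 3-(methoxymethoxy)prop-1-ene
Conditions: MeOCH2Cl, iPr2NEt, CH2Cl2, 0 °C → rt
Reagents that add atoms: chloromethyl methyl ether, COCCl
Why: O-Alkylation of the alcohol by the chloromethyl ether under amine base (methoxymethyl ether formation) gives the allyl ether needed for the alkoxyallylborane.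

Step 6
Reactants: 8 lactol (3R,4S,5S)-5-(chloromethyl)-3-(hydroxymethyl)-4-[4-(trimethylsilyl)but-3-yn-1-yl]oxolan-2-ol; 10 3-(methoxymethoxy)prop-1-ene
Product: 12 (2S,3S,4R,5S,6S)-1-chloro-4-(hydroxymethyl)-6-(methoxymethoxy)-3-[4-(trimethylsilyl)but-3-yn-1-yl]oct-7-ene-2,5-diol, via allylborane 11 (not isolated)
Conditions: 10, s-BuLi, THF, −78 °C; (+)-Ipc2BOMe; BF3·OEt2, −78 °C; then 8 (one third equivalent), −78 °C → rt; H2O2, pH 7 phosphate buffer, 0 °C
Reagents that add atoms: none
Why: Asymmetric γ-alkoxyallylboration of the open hydroxy-aldehyde form of the lactol proceeds through a closed chair transition state, in which the (Z)-alkoxyallyl geometry gives the 8,9-syn relationship and the isopinocampheyl groups derived from (−)-α-pinene select the aldehyde face that sets C9, and with it C8, as required.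

Step 7
Reactants: 12 chlorotriol (2S,3S,4R,5S,6S)-1-chloro-4-(hydroxymethyl)-6-(methoxymethoxy)-3-[4-(trimethylsilyl)but-3-yn-1-yl]oct-7-ene-2,5-diol
Product: 13 O9,O14-isopropylidene chlorohydrin (acetonide of 12, 5-OH free)
Conditions: Me2C(OMe)2, pyridinium p-toluenesulfonate (cat.), CH2Cl2, rt
Reagents that add atoms: 2,2-dimethoxypropane, COC(C)(C)OC
Why: Acid-catalysed transketalisation closes the six-membered acetonide of the 1,3-diol (O9/O14) in preference to any seven- or eight-membered ketal, so that only the C5 hydroxyl stays free.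

Step 8
Reactants: 13 O9,O14-isopropylidene chlorohydrin
Product: 15 diene allylic alcohol (5-hydroxy carbinol bearing vinyl C6; 8-OMOM carbon bearing vinyl C7), via epoxide 14 (not isolated)
Conditions: Me3S+ I− (5 equiv), n-BuLi (4.5 equiv), THF, −10 °C → rt
Reagents that add atoms: trimethylsulfonium iodide, C[S+](C)C.[I-]
Why: The sulfonium ylide first acts as base to close the chlorohydrin to the terminal epoxide, then opens it at C6 and eliminates dimethyl sulfide (one-carbon homologation of an epoxide to an allylic alcohol), the C5–O bond and hence the C5 configuration being untouched.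

Step 9
Reactants: 15 diene allylic alcohol
Product: 16 cyclohept-6-en-5β-ol (1β-silylbutynyl, 8β-OMOM, 9α,14-O-isopropylidene)
Conditions: second-generation Grubbs catalyst RuCl2(=CHPh)(PCy3)(H2IMes) (5 mol%), CH2Cl2 (5 mM), 40 °C
Reagents that add atoms: none
Why: Ring-closing metathesis of the two terminal vinyl groups forms the seven-membered ring with a cis C6=C7 bond, the silyl cap keeping the alkyne out of enyne metathesis.

Step 10
Reactants: 16 cyclohept-6-en-5β-ol
Product: 18 ethyl ester (cyclohept-5-ene, 7β-CH2CO2Et), via ketene acetal 17 (not isolated)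
Conditions: MeC(OEt)3, EtCO2H (cat.), xylenes, 140 °C, EtOH distilled off
Reagents that add atoms: triethyl orthoacetate, CCOC(C)(OCC)OCC
Why: Johnson–Claisen rearrangement of the mixed ketene acetal is a suprafacial [3,3] shift across the ring, so the 5β C–O bond is exchanged for a 7β C–C bond (C7 set, cis to 8β-O) and the alkene moves to C5=C6.

Step 11
Reactants: 18 ethyl ester
Product: 19 cycloheptene acid (7β-CH2CO2H, 1β-but-3-ynyl, 8β-OMOM, 9α,14-O-isopropylidene)
Conditions: LiOH, THF/MeOH/H2O, rt; then 1 M HCl to pH 4 at 0 °C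
Reagents that add atoms: lithium hydroxide, [Li+].[OH-]
Why: Saponification of the ester and base-induced protodesilylation of the alkynylsilane occur in one operation, acetonide and methoxymethyl ether being stable to hydroxide.

Step 12
Reactants: 19 cycloheptene acid
Product: 20 8β-(methoxymethoxy)-9α,14-(isopropylidenedioxy)guai-4(15)-en-6α,12-olide
Conditions: Ph3PAuNTf2 (5 mol%), CH2Cl2 (0.05 M), rt
Reagents that add atoms: none
Why: Ph3PAuNTf2 (monovalent gold) π-activates the terminal alkyne, the C5=C6 alkene attacks C4 to give a cyclopropyl gold carbene (C4–C5–C6), the carboxylic acid opens this at C6 from the rear, and protodeauration of the vinyl gold leaves the C4=C15 exo-methylene. The closest known reaction type is the gold-catalysed 1,6-enyne cyclisation with capture by an internal oxygen nucleophile (hydroxy- and carboxy-cyclisation). The cyclopentane closes 5-exo-dig (C4–C5) and the γ-lactone closes by 5-exo attack of the carboxyl oxygen on C6 of the cyclopropane. C5 is controlled by the three-atom tether from the 1β side chain, which reaches only the β face of the alkene (cis ring fusion, H-5α), and C6 by the inversion in the ring opening, which places the oxygen α and makes the lactone trans-fused. The step needs 5-exo over 6-endo closure and capture over skeletal rearrangement; the terminal alkyne and the tethered acid (five-membered ring onto the secondary cationic C6) favour both, and the acetal oxygens at C8 and C9 are weaker nucleophiles than the acid.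

Step 13
Reactants: 20 guai-4(15)-en-6α,12-olide
Product: 23 8β-(methoxymethoxy)-9α,14-(isopropylidenedioxy)guaia-4(15),11(13)-dien-6α,12-olide, via Mannich base 21 (not isolated), via ammonium iodide 22 (not isolated)
Conditions: LiN(iPr)2, THF, −78 °C; CH2=NMe2+ I−, −78 °C → rt; then MeI, MeOH, rt; then aqueous NaHCO3, CH2Cl2, rt
Reagents that add atoms: N,N-dimethylmethyleneiminium iodide, C=[N+](C)C.[I-]
Why: Eschenmoser methylenation aminomethylates the lactone enolate at C11, and quaternisation followed by base-induced elimination of trimethylamine gives the exocyclic C11=C13 bond without creating a stereocentre.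

Step 14
Reactants: 23 acetonide dienolide
Product: 24 9α,14-dihydroxy-8β-(methoxymethoxy)guaia-4(15),11(13)-dien-6α,12-olide
Conditions: AcOH/THF/H2O (3:1:1), 40 °C
Reagents that add atoms: none
Why: Mild aqueous acid hydrolyses the acetonide while the methoxymethyl ether, both exocyclic alkenes and the lactone survive.

Step 15
Reactants: 24 9α,14-diol
Product: 25 14-(tert-butyldiphenylsilyloxy)-9α-hydroxy-8β-(methoxymethoxy)guaia-4(15),11(13)-dien-6α,12-olide
Conditions: t-BuPh2SiCl, imidazole, CH2Cl2, 0 °C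
Reagents that add atoms: tert-butyl(chloro)diphenylsilane, CC(C)(C)[Si](Cl)(c1ccccc1)c1ccccc1
Why: Silylation with the bulky chlorosilane is selective for the primary C14 hydroxyl over the hindered secondary C9 hydroxyl.

Step 16
Reactants: 25 14-silyl ether
Product: 26 9α-acetoxy-14-(tert-butyldiphenylsilyloxy)-8β-(methoxymethoxy)guaia-4(15),11(13)-dien-6α,12-olide
Conditions: Ac2O, pyridine, 4-(dimethylamino)pyridine (cat.), CH2Cl2, rt
Reagents that add atoms: acetic anhydride, CC(=O)OC(C)=O
Why: Aminopyridine-catalysed acylation acetylates the only free hydroxyl (9α).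

Step 17
Reactants: 26 9α-acetate
Product: 27 9α-acetoxy-14-(tert-butyldiphenylsilyloxy)-8β-hydroxyguaia-4(15),11(13)-dien-6α,12-olide
Conditions: Me2BBr, CH2Cl2, −78 °C; then THF/aqueous NaHCO3, −78 → 0 °C
Reagents that add atoms: none
Why: Bromoborane cleavage of the formaldehyde acetal at −78 °C removes the methoxymethyl ether without touching silyl ether, acetate or alkenes, and the cold bicarbonate quench limits acetyl migration from O9 to O8.

Step 18
Reactants: 27 8β-alcohol; 28 (R)-2-methylbutanoic acid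
Product: 29 9α-acetoxy-14-(tert-butyldiphenylsilyloxy)-8β-[(R)-2-methylbutanoyloxy]guaia-4(15),11(13)-dien-6α,12-olide
Conditions: N,N'-dicyclohexylcarbodiimide, 4-(dimethylamino)pyridine, CH2Cl2, 0 °C → rt
Reagents that add atoms: none
Why: Steglich esterification acylates the 8β-hydroxyl through the acylpyridinium ion, and the acid's stereocentre is carried over unchanged.

Step 19
Reactants: 29 silyl diester
Product: 30 9α-acetoxy-14-hydroxy-8β-[(R)-2-methylbutanoyloxy]guaia-4(15),11(13)-dien-6α,12-olide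
Conditions: HF·pyridine, pyridine, THF, 0 °C → rt
Reagents that add atoms: none
Why: Acidic fluoride desilylation frees the primary alcohol without the base-induced acyl migration or conjugate addition that a basic fluoride source could cause.

Step 20
Reactants: 30 14-alcohol
Product: 31 9α-acetoxy-8β-[(R)-2-methylbutanoyloxy]-14-oxoguaia-4(15),11(13)-dien-6α,12-olide
Conditions: Dess–Martin periodinane, NaHCO3, CH2Cl2, 0 °C → rt
Reagents that add atoms: none
Why: Dess–Martin oxidation under buffered, non-basic conditions gives the aldehyde without β-elimination of the 9-acetate.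

Step 21
Reactants: 31 14-aldehyde
Product: 32 9α-acetoxy-4α,15-epoxy-8β-[(R)-2-methylbutanoyloxy]-14-oxoguai-11(13)-en-6α,12-olide
Conditions: dimethyldioxirane (acetone solution, 1.1 equiv), CH2Cl2, −20 → 0 °C
Reagents that add atoms: dimethyldioxirane, CC1(C)OO1
Why: Dioxirane epoxidation attacks the electron-rich 1,1-disubstituted C4=C15 alkene on the convex α face (the face of H-1 and H-5), placing the epoxide oxygen α at C4, and leaves the electron-poor methylene lactone and the aldehyde alone.

Step 22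
Reactants: 32 epoxy aldehyde
Product: 34 9α-acetoxy-4β,14-epoxy-15-hydroxy-8β-[(R)-2-methylbutanoyloxy]guaia-10(14),11(13)-dien-6α,12-olide (CNP0013863.3), via lactol 33 (not isolated)
Conditions: pyridinium p-toluenesulfonate (10 mol%), water-saturated CH2Cl2, rt; then 4 Å molecular sieves, 35 °C
Reagents that add atoms: none
Why: Under mild acid C10 equilibrates through the enol so that the formyl group can reach the β face, its hydrate oxygen opens the epoxide at the tertiary C4 with inversion (acid-catalysed intramolecular epoxide opening, which sets the 4β C–O bond and frees C15–OH), and acid-catalysed dehydration of the resulting lactol across C10–C14 gives the enol ether.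

**Compound list**

1 | (S)-5-(hydroxymethyl)furan-2(5H)-one | O=C1C=C[C@@H](CO)O1 | starting material
2 | (S)-5-(chloromethyl)furan-2(5H)-one | O=C1C=C[C@@H](CCl)O1 | intermediate
3 | (4-bromobut-1-yn-1-yl)trimethylsilane | C[Si](C)(C)C#CCCBr | starting material
4 | [4-(trimethylsilyl)but-3-yn-1-yl]magnesium bromide | C[Si](C)(C)C#CCC[Mg]Br | intermediate
5 | {[(4S,5S)-5-(chloromethyl)-4-[4-(trimethylsilyl)but-3-yn-1-yl]-4,5-dihydrofuran-2-yl]oxy}trimethylsilane (silyl ketene acetal of 6) | C[Si](C)(C)OC1=C[C@H](CCC#C[Si](C)(C)C)[C@@H](CCl)O1 | intermediate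
6 | (4S,5S)-5-(chloromethyl)-4-[4-(trimethylsilyl)but-3-yn-1-yl]oxolan-2-one (4,5-trans) | O=C1C[C@H](CCC#C[Si](C)(C)C)[C@@H](CCl)O1 | intermediate
7 | (3R,4S,5S)-5-(chloromethyl)-3-(hydroxymethyl)-4-[4-(trimethylsilyl)but-3-yn-1-yl]oxolan-2-one (all-trans) | O=C1[C@@H](CO)[C@H](CCC#C[Si](C)(C)C)[C@@H](CCl)O1 | intermediate
8 | (3R,4S,5S)-5-(chloromethyl)-3-(hydroxymethyl)-4-[4-(trimethylsilyl)but-3-yn-1-yl]oxolan-2-ol (lactol, both anomers) | OC1[C@@H](CO)[C@H](CCC#C[Si](C)(C)C)[C@@H](CCl)O1 | intermediate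
9 | prop-2-en-1-ol | C=CCO | starting material
10 | 3-(methoxymethoxy)prop-1-ene | C=CCOCOC | intermediate
11 | [(Z)-3-(methoxymethoxy)prop-2-en-1-yl]diisopinocampheylborane (isopinocampheyl groups from (−)-α-pinene) | COCO/C=C\CB([C@H]1C[C@H]2C[C@@H]([C@@H]1C)C2(C)C)[C@H]1C[C@H]2C[C@@H]([C@@H]1C)C2(C)C | intermediate
12 | (2S,3S,4R,5S,6S)-1-chloro-4-(hydroxymethyl)-6-(methoxymethoxy)-3-[4-(trimethylsilyl)but-3-yn-1-yl]oct-7-ene-2,5-diol (chain = guaiane C6–C5–C1–C10–C9–C8–C7) | C=C[C@H](OCOC)[C@@H](O)[C@@H](CO)[C@H](CCC#C[Si](C)(C)C)[C@H](O)CCl | intermediate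
13 | O9,O14-isopropylidene derivative of 12 (2,2-dimethyl-1,3-dioxane; C5 chlorohydrin free) | C=C[C@H](OCOC)[C@H]1OC(C)(C)OC[C@H]1[C@H](CCC#C[Si](C)(C)C)[C@H](O)CCl | intermediate
14 | 5,6-epoxide derived from 13 (terminal oxirane, C5 configuration retained) | C=C[C@H](OCOC)[C@H]1OC(C)(C)OC[C@H]1[C@H](CCC#C[Si](C)(C)C)[C@H]2CO2 | intermediate
15 | diene allylic alcohol: C5 carbinol (β-OH in guaiane sense) bearing vinyl C6, 1β-silylbutynyl, O9,O14-acetonide, 8β-OMOM carbon bearing vinyl C7 | C=C[C@H](OCOC)[C@H]1OC(C)(C)OC[C@H]1[C@H](CCC#C[Si](C)(C)C)[C@H](O)C=C | intermediate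
16 | 1β-[4-(trimethylsilyl)but-3-yn-1-yl]-8β-(methoxymethoxy)-9α,14-(isopropylidenedioxy)cyclohept-6-en-5β-ol (ring C1–C5–C6=C7–C8–C9–C10, C14 α on C10) | O[C@@H]1C=C[C@H](OCOC)[C@H]2OC(C)(C)OC[C@H]2[C@@H]1CCC#C[Si](C)(C)C | intermediate
17 | 1-ethoxyvinyl ether of 16 (mixed ketene acetal) | C=C(OCC)O[C@@H]1C=C[C@H](OCOC)[C@H]2OC(C)(C)OC[C@H]2[C@@H]1CCC#C[Si](C)(C)C | intermediate
18 | ethyl ester: cyclohept-5-ene with 7β-CH2CO2Et, 8β-OMOM, 9α,14-O-isopropylidene, 1β-silylbutynyl | CCOC(=O)C[C@H]1C=C[C@@H](CCC#C[Si](C)(C)C)[C@@H]2COC(C)(C)O[C@@H]2[C@H]1OCOC | intermediate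
19 | cycloheptene acid: 7β-CH2CO2H, 8β-OMOM, 9α,14-O-isopropylidene, 1β-(but-3-yn-1-yl), C5=C6 | OC(=O)C[C@H]1C=C[C@@H](CCC#C)[C@@H]2COC(C)(C)O[C@@H]2[C@H]1OCOC | intermediate
20 | 8β-(methoxymethoxy)-9α,14-(isopropylidenedioxy)guai-4(15)-en-6α,12-olide (H-1α, H-5α, H-6β, H-7α, H-10β) | C=C1CC[C@@H]2[C@H]1[C@H]3OC(=O)C[C@@H]3[C@H](OCOC)[C@H]4OC(C)(C)OC[C@@H]24 | intermediate
21 | 11-[(dimethylamino)methyl] derivative of 20 (C11 epimers) | C=C1CC[C@@H]2[C@H]1[C@H]3OC(=O)C(CN(C)C)[C@@H]3[C@H](OCOC)[C@H]4OC(C)(C)OC[C@@H]24 | intermediate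
22 | 11-[(trimethylammonio)methyl] derivative of 20, iodide | C=C1CC[C@@H]2[C@H]1[C@H]3OC(=O)C(C[N+](C)(C)C)[C@@H]3[C@H](OCOC)[C@H]4OC(C)(C)OC[C@@H]24.[I-] | intermediate
23 | 8β-(methoxymethoxy)-9α,14-(isopropylidenedioxy)guaia-4(15),11(13)-dien-6α,12-olide | C=C1CC[C@@H]2[C@H]1[C@H]3OC(=O)C(=C)[C@@H]3[C@H](OCOC)[C@H]4OC(C)(C)OC[C@@H]24 | intermediate
24 | 9α,14-dihydroxy-8β-(methoxymethoxy)guaia-4(15),11(13)-dien-6α,12-olide | C=C1CC[C@@H]2[C@H]1[C@H]3OC(=O)C(=C)[C@@H]3[C@H](OCOC)[C@@H](O)[C@H]2CO | intermediate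
25 | 14-(tert-butyldiphenylsilyloxy)-9α-hydroxy-8β-(methoxymethoxy)guaia-4(15),11(13)-dien-6α,12-olide | C=C1CC[C@@H]2[C@H]1[C@H]3OC(=O)C(=C)[C@@H]3[C@H](OCOC)[C@@H](O)[C@H]2CO[Si](c4ccccc4)(c5ccccc5)C(C)(C)C | intermediate
26 | 9α-acetoxy-14-(tert-butyldiphenylsilyloxy)-8β-(methoxymethoxy)guaia-4(15),11(13)-dien-6α,12-olide | C=C1CC[C@@H]2[C@H]1[C@H]3OC(=O)C(=C)[C@@H]3[C@H](OCOC)[C@@H](OC(C)=O)[C@H]2CO[Si](c4ccccc4)(c5ccccc5)C(C)(C)C | intermediate
27 | 9α-acetoxy-14-(tert-butyldiphenylsilyloxy)-8β-hydroxyguaia-4(15),11(13)-dien-6α,12-olide | C=C1CC[C@@H]2[C@H]1[C@H]3OC(=O)C(=C)[C@@H]3[C@H](O)[C@@H](OC(C)=O)[C@H]2CO[Si](c4ccccc4)(c5ccccc5)C(C)(C)C | intermediate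
28 | (R)-2-methylbutanoic acid | CC[C@@H](C)C(=O)O | starting material
29 | 9α-acetoxy-14-(tert-butyldiphenylsilyloxy)-8β-[(R)-2-methylbutanoyloxy]guaia-4(15),11(13)-dien-6α,12-olide | C=C1CC[C@@H]2[C@H]1[C@H]3OC(=O)C(=C)[C@@H]3[C@H](OC(=O)[C@H](C)CC)[C@@H](OC(C)=O)[C@H]2CO[Si](c4ccccc4)(c5ccccc5)C(C)(C)C | intermediate
30 | 9α-acetoxy-14-hydroxy-8β-[(R)-2-methylbutanoyloxy]guaia-4(15),11(13)-dien-6α,12-olide | C=C1CC[C@@H]2[C@H]1[C@H]3OC(=O)C(=C)[C@@H]3[C@H](OC(=O)[C@H](C)CC)[C@@H](OC(C)=O)[C@H]2CO | intermediate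
31 | 9α-acetoxy-8β-[(R)-2-methylbutanoyloxy]-14-oxoguaia-4(15),11(13)-dien-6α,12-olide (H-10β) | C=C1CC[C@@H]2[C@H]1[C@H]3OC(=O)C(=C)[C@@H]3[C@H](OC(=O)[C@H](C)CC)[C@@H](OC(C)=O)[C@H]2C=O | intermediate
32 | 9α-acetoxy-4α,15-epoxy-8β-[(R)-2-methylbutanoyloxy]-14-oxoguai-11(13)-en-6α,12-olide | C1O[C@@]12CC[C@@H]3[C@H]2[C@H]4OC(=O)C(=C)[C@@H]4[C@H](OC(=O)[C@H](C)CC)[C@@H](OC(C)=O)[C@H]3C=O | intermediate
33 | lactol: 9α-acetoxy-4β,14-epoxy-14,15-dihydroxy-8β-[(R)-2-methylbutanoyloxy]guai-11(13)-en-6α,12-olide (H-10α; C14 epimers) | OC[C@]12CC[C@@H]3[C@H]1[C@H]4OC(=O)C(=C)[C@@H]4[C@H](OC(=O)[C@H](C)CC)[C@@H](OC(C)=O)[C@@H]3C(O)O2 | intermediate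
34 | 9α-acetoxy-4β,14-epoxy-15-hydroxy-8β-[(R)-2-methylbutanoyloxy]guaia-10(14),11(13)-dien-6α,12-olide (CNP0013863.3) | C=C1C(=O)O[C@H]2[C@H]1[C@H](OC(=O)[C@H](C)CC)[C@@H](OC(C)=O)C1=CO[C@@]3(CO)CC[C@@H]1[C@@H]23 | target

**Step count and risks**

Total: 22 steps. Longest linear sequence: 21 steps (steps 1–4 and 6–22 from compound 1; step 5 is a one-step side branch).

Steps most likely to fail:

Step 22. The isomerisation may stall at the lactol. The oxocarbenium ion may instead be trapped by the freed C15 hydroxyl as a cage acetal, or the 9-acetate, allylic once the enol ether exists, may ionise under the acid. The fallback sets out from epoxy aldehyde 32. Wet pyridinium p-toluenesulfonate without sieves is used to stop at lactol 33, which is isolated. Trifluoroacetic anhydride and iPr2NEt (CH2Cl2, −20 °C → rt) acylate both hydroxyls to the bis(trifluoroacetate) F1, whose anomeric trifluoroacetate is eliminated by the amine to the enol ether 15-trifluoroacetate F2. Brief NaHCO3/MeOH at 0 °C cleaves only the trifluoroacetate and the route is rejoined at target 34.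

Step 12. The cyclopropyl gold carbene may rearrange to a diene or close 6-endo before the acid captures C6, because the trans-lactone requires backside attack on the α face by a tether anchored on the β face. The fallback sets out from acid 19. Me3SiCHN2 (MeOH/toluene) gives the methyl ester F3. m-Chloroperbenzoic acid (NaHCO3, CH2Cl2, 0 °C) epoxidises the ring alkene on the α face, opposite the 1β and 7β side chains, to the 5α,6α-epoxide F4. Cp2TiCl (trivalent titanium, from Cp2TiCl2 and Zn, THF, with 1,4-cyclohexadiene) opens the epoxide reductively, and the C5 radical closes 5-exo-dig onto the alkyne with cis ring fusion to the 6α-hydroxy ester F5. Warming with pyridinium p-toluenesulfonate in toluene lactonises F5 and the route is rejoined at lactone 20.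

Step 6. Slow ring opening of the lactol and protonolysis of the allylborane by the two free hydroxyls may cut conversion and facial control. The fallback sets out from lactone 7. MeNHOMe·HCl/Me3Al (CH2Cl2) opens it to the Weinreb amide diol F6. Et3SiCl/imidazole gives the bis(triethylsilyl) ether F7, and iBu2AlH (THF, −78 °C) gives the free aldehyde F8. The same allylborane 11 then adds to give the homoallylic alcohol F9. Camphorsulfonic acid with 2,2-dimethoxypropane in MeOH/CH2Cl2 removes both silyl ethers and closes the O9/O14 acetonide, and the route is rejoined at acetonide 13.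

Further compounds
F1 | step 22 | bis(trifluoroacetate) of lactol 33 (14-O and 15-O) | O=C(OC[C@]12CC[C@@H]3[C@H]1[C@H]4OC(=O)C(=C)[C@@H]4[C@H](OC(=O)[C@H](C)CC)[C@@H](OC(C)=O)[C@@H]3C(OC(=O)C(F)(F)F)O2)C(F)(F)F
F2 | step 22 | 15-O-trifluoroacetate of target 34 | O=C(OC[C@]12CC[C@@H]3[C@H]1[C@H]4OC(=O)C(=C)[C@@H]4[C@H](OC(=O)[C@H](C)CC)[C@@H](OC(C)=O)C3=CO2)C(F)(F)F
F3 | step 12 | methyl ester of acid 19 | COC(=O)C[C@H]1C=C[C@@H](CCC#C)[C@@H]2COC(C)(C)O[C@@H]2[C@H]1OCOC
F4 | step 12 | 5α,6α-epoxide of methyl ester F3 | COC(=O)C[C@H]1[C@@H]2O[C@@H]2[C@@H](CCC#C)[C@@H]3COC(C)(C)O[C@@H]3[C@H]1OCOC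
F5 | step 12 | methyl 6α-hydroxy-8β-(methoxymethoxy)-9α,14-(isopropylidenedioxy)guai-4(15)-en-12-oate | C=C1CC[C@@H]2[C@H]1[C@@H](O)[C@H](CC(=O)OC)[C@H](OCOC)[C@H]4OC(C)(C)OC[C@@H]24
F6 | step 6 | Weinreb amide diol from lactone 7 (N-methoxy-N-methyl amide at C9; 5-OH and 14-OH free) | CON(C)C(=O)[C@@H](CO)[C@H](CCC#C[Si](C)(C)C)[C@H](O)CCl
F7 | step 6 | 5,14-bis(triethylsilyl) ether of F6 | CON(C)C(=O)[C@@H](CO[Si](CC)(CC)CC)[C@H](CCC#C[Si](C)(C)C)[C@H](O[Si](CC)(CC)CC)CCl
F8 | step 6 | C9 aldehyde from F7 | O=C[C@@H](CO[Si](CC)(CC)CC)[C@H](CCC#C[Si](C)(C)C)[C@H](O[Si](CC)(CC)CC)CCl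
F9 | step 6 | 5,14-bis(triethylsilyl) ether of chlorotriol 12 | C=C[C@H](OCOC)[C@@H](O)[C@@H](CO[Si](CC)(CC)CC)[C@H](CCC#C[Si](C)(C)C)[C@H](O[Si](CC)(CC)CC)CCl
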